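## Analysis of the target

The target is a dimeric dibenzylbutyrolactone lignan. Two γ-butyrolactones each carry a 3,4-dimethoxybenzyl (veratryl) group at C4 and an arylmethyl group at C3. The C3 arylmethyl groups are ring A (3-methoxy-4-aryloxybenzyl) and ring B (3-aryloxy-4-hydroxy-5-methoxybenzyl), joined by a diaryl ether between the C4 oxygen of ring A and C3 of ring B.

There are four stereocentres, C3 and C4 of each lactone, and all four are S. The substituents are trans within each lactone. The two lactones have the same absolute configuration but are separated by the achiral diaryl ether, so neither can steer the other.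

The sensitive sites are the epimerizable C3 centres, the lactones (hydroxide and nucleophiles), the oxidation-prone phenol of ring B and the electron-rich benzylic positions.

The synthesis is hard for two reasons. The ether oxygen is flanked by an ortho-methoxy group on ring A and an ortho-oxygen on ring B, so a direct aryl–oxygen coupling joins two electron-rich, ortho-substituted arenes. The lactone unit also enters twice, so any enantiomeric impurity in it reappears as diastereomeric dimers.

The strategy rests on ring A. Its C1 carbon substituent, C3 methoxy and C4 aryloxy groups are the pattern of a 4-aryloxy-3-oxocyclohex-1-ene-1-carboxylate. Ring A can therefore be grown on the α-carbon of an aryloxyacetone made from ring B and aromatized afterwards. The ether oxygen then enters by a plain phenol O-alkylation.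

## Retrosynthetic reasoning

**29 to 28.** The free phenol of target 29 is carried as the benzyl ether 28 and released last. Hydrogenolysis is safe at that point because 28 has no alkene and no other cleavable benzylic C–O bond; the diaryl ether and the lactone CH2–O bonds are not affected.

**28 to 15 and two molecules of 24.** Both C3–CH2(aryl) bonds are cut. Each C3 is α to a lactone carbonyl and so is an enolate carbon, and the C4 veratryl group of lactone 24 shields one face. Both C3 centres therefore derive from the single C4 centre of one building block used twice. The forward reaction must alkylate the bis(benzyl bromide) 15 at both arms, anti to the C4 substituent each time, without epimerization.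

**24 to 22, 19, 16, 17 and 20.** The lactone is opened at its ester C–O bond to hydroxy ester 23, which comes from imide 22 by reductive removal of the auxiliary. Cutting the bond between the stereocentre and the acetate carbon gives imide 19 and bromoacetate 20. Imide 19 is the acylation product of acid 16 and oxazolidinone 17. The (R)-auxiliary is chosen because it places the incoming acetate so that the new centre is S. The gain is a configuration that is predictable and can be purified at the diastereomeric imide 22 before the lactone is used twice.

**15 to 14, 13 and 12.** These are functional-group changes only. The two benzylic bromides come from diol 14, and the diol from diester 13, whose methyl ester (ring B) and ethyl ester (ring A) are reduced together. The ring A methoxy group of 13 comes from phenol 12 by O-methylation.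

**12 to 11.** Phenol 12 is one dehydrogenation above cyclohexenone 11. The phenol oxygen is the ketone oxygen of 11, the ester carbon is already in place at C1, and the aryloxy group already sits on C4. The forward reaction must remove two hydrogens without expelling the aryloxy group.

**11 to 4 and 8 (key disconnection).** The C4–C5 and C1–C2 bonds of ring A are cut. This leaves aryloxyacetone 4, which supplies C2, C3 and C4 with both oxygens, and vinyl ketoester 8, which supplies C5, C6, C1 and the ester carbon. The cut is made here because it removes the aryl–oxygen bond-forming problem altogether and fixes the 1,3,4-pattern by construction. The forward reaction needs a conjugate addition at the oxygen-bearing carbon of 4 followed by aldol condensation of its methyl group onto the ketoester carbonyl.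

**4 to 2 and 3; 2 to 1; 8 to 5 and 6.** Ketone 4 comes from phenol 2 and chloroacetone 3 by O-alkylation; this is the step that actually makes the future diaryl ether C–O bond. Phenol 2 comes from catechol 1 by benzylation of the more acidic hydroxyl para to the ester. Ketoester 8 comes from mono-acylation of vinyl nucleophile 6 by oxalate 5.

## Alternatives that were turned down

**Alternative 1:** The lactone building block A1 (the same compound as 24) is disconnected at O1–C5, back to the prochiral cyclobutanone A2, 3-(3,4-dimethoxybenzyl)cyclobutan-1-one.
- Forward key step: an aerobic, flavin-dependent Baeyer–Villiger monooxygenase inserts oxygen into one of the two enantiotopic C–C bonds next to the carbonyl of A2, expanding the ring and setting C4 in one catalytic step.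
- For it: no auxiliary and no cryogenic enolate chemistry; A2 is achiral and reachable in two steps by a ketene cycloaddition; the atom economy is better than that of steps 9 to 11. On the lactone itself this alternative is as short as, or shorter than, the auxiliary sequence used here.
- Against it: it addresses only the one-stereocentre building block and leaves the crowded diaryl ether and the pattern of ring A unsolved. The sense and level of enantiotopic discrimination on 3-benzylcyclobutanones depend on the enzyme and on the arene substituents, so the (S) product would have to be found by screening. Because the lactone enters the target twice, any shortfall in enantiopurity shows up as diastereomeric dimers.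
- Comparison: the chosen route offers in its place a configuration predictable from the auxiliary and purifiable at imide 22, and it spends its one uncertain step on the diaryl ether core and not on a fragment that is accessible in several ways.

**Alternative 2:** The C3–C4 bond of each lactone is disconnected in an acyclic precursor.
- Forward key step: both ester arms of a diaryl ether bis(3-arylpropanoate), esterified with an enantiopure E-allylic alcohol that already carries the veratryl group, are converted to silyl ketene acetals. These rearrange through chair transition states to the bis-acid A3, forming both C3–C4 bonds and all four stereocentres without closing a ring.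
- For it: C3 and C4 are made together in one operation, acyclic stereocontrol through the chair is well understood, and no strong base meets a finished lactone or a benzylic halide. On these points it is stronger than the chosen route.
- Against it: the diaryl ether must exist before the key step, so the hardest bond is not addressed. The allylic alcohol partner needs its own enantioselective synthesis. Both independent arms must enolize with the same ketene acetal geometry, and any leakage multiplies into several diastereomers. After the rearrangement each arm still needs oxidative cleavage of its propenyl group in the presence of four electron-rich arenes, then reduction and lactonization.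
- Comparison: the chosen strategy offers a short sequence after its key step, a trans relationship set on a cyclic enolate where it is the kinetic and thermodynamic preference, and a solution to the diaryl ether.

**Alternative 3:** Both C3–CH2 bonds are cut.
- Forward key step: two equivalents of the lithium enolate of A1 are alkylated by the O-benzyl diaryl ether bis(benzyl bromide) A5 (the same compound as 15) to give A4, the O-benzyl ether of the target (the same compound as 28).
- For it: maximal convergence and a reliably trans-selective alkylation.
- Against it as a strategy: it does not say where A5 comes from. It presupposes an aryl C–O coupling between a phenol with an ortho-benzyloxy group and an aryl halide with an ortho-methoxy group. Copper-mediated couplings are slowed by ortho substituents on both partners and by an electron-rich halide, and a substitution on an activated fluoroarene needs a para acceptor and forcing conditions.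
- Comparison: the disconnection itself is not rejected; it is step 12 of the chosen route, so on the endgame the two are equal. With a direct coupling, Alternative 3 would be about three steps shorter, and that is conceded. The chosen strategy offers in its place an ether oxygen introduced by simple phenol O-alkylation, a ring A substitution pattern fixed by ring construction, and independence from metal-mediated coupling. The coupling is kept as the fallback.

Key step: step 4

Remark on the chemistry: the SMILES is read as (3S,4S) in both lactone rings (trans in each), the mirror-image series of the common natural (3R,4R) dibenzylbutyrolactones. Methyl 3,4-dihydroxy-5-methoxybenzoate (1) is taken as a purchasable starting material.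

## Route

Step 1
Reactants: 1 methyl 3,4-dihydroxy-5-methoxybenzoate
Product: 2 methyl 4-(benzyloxy)-3-hydroxy-5-methoxybenzoate
Conditions: BnBr (1.05 equiv), NaHCO3, NaI (cat.), DMF, 40 °C
Reagents that add atoms: benzyl bromide, BrCc1ccccc1
Why: Williamson etherification under a weak base; only the 4-hydroxyl, para to the ester and therefore the most acidic, is ionized to a useful extent, so benzylation should occur there and leave the 3-hydroxyl free.

Step 2
Reactants: 2 methyl 4-(benzyloxy)-3-hydroxy-5-methoxybenzoate; 3 chloroacetone
Product: 4 methyl 4-(benzyloxy)-3-methoxy-5-(2-oxopropoxy)benzoate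
Conditions: K2CO3, KI (cat.), acetone, reflux
Reagents that add atoms: none
Why: Williamson O-alkylation of the remaining phenol with an α-halo ketone (Finkelstein activation by iodide); this ordinary SN2 step forms the C–O bond that later becomes the diaryl ether.

Step 3
Reactants: 5 diethyl oxalate; 6 vinylmagnesium bromide
Product: 8 ethyl 2-oxobut-3-enoate, via magnesium hemiketal alkoxide 7 (not isolated)
Conditions: 6 added slowly to 5, THF/Et2O, −78 °C; 1 M HCl quench at −78 °C; BHT (trace); kept cold in CH2Cl2 and used at once
Reagents that add atoms: none
Why: Mono-acylation of a Grignard reagent by a dialkyl oxalate; the chelated tetrahedral adduct 7 persists at −78 °C and collapses to the ketone only on acidic quench, which should prevent a second addition.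

Step 4
Reactants: 4 methyl 4-(benzyloxy)-3-methoxy-5-(2-oxopropoxy)benzoate; 8 ethyl 2-oxobut-3-enoate
Product: 11 ethyl 4-[2-(benzyloxy)-3-methoxy-5-(methoxycarbonyl)phenoxy]-3-oxocyclohex-1-ene-1-carboxylate (racemic), via diketo ester 9 (not isolated), via cyclic ketol 10 (not isolated)
Conditions: pyrrolidine (30 mol %), AcOH (30 mol %), CH2Cl2, 0 °C → rt, 8 (1.5 equiv) added over 3 h; then TsOH·H2O (20 mol %), PhMe, 60 °C
Reagents that add atoms: none
Why: Pyrrolidinium acetate converts ketone 4 into an enamine, preferentially toward the aryloxy-bearing carbon, because that C–H is the more acidic one and the oxygen substituent stabilises the enamine double bond, as is usual for α-oxygenated acetones. This enamine adds to the unsubstituted β-carbon of 8 (directly or through a hetero-Diels–Alder adduct that opens on hydrolysis), forming C4–C5 of ring A and giving diketo ester 9. A second enamine, now on the methyl group because the aryloxy carbon has become tertiary, attacks the strongly electrophilic ketoester carbonyl in a 6-(enolexo)-exo-trig aldol closure that forms C1–C2 and gives ketol 10; acid-assisted E1cB dehydration then delivers the doubly conjugated enone 11. The closest known reaction type is the amine-catalysed Robinson annulation of ketones with vinyl ketones and with β,γ-unsaturated α-ketoesters. Within 9 every other enol and carbonyl pairing would close a four-membered ring, so the constitution of 11 depends only on the site of the Michael addition, and this regioselectivity is the one selectivity the step needs; it is secured by the α-oxygen of 4. The two stereocentres formed on the way (C4 of ring A and the carbinol carbon of 10) are not controlled and need not be, since dehydration and the later aromatization remove both. Slow addition of 8 keeps its concentration low and should hold back its self-condensation and a second Michael addition.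

Step 5
Reactants: 11 ethyl 4-[2-(benzyloxy)-3-methoxy-5-(methoxycarbonyl)phenoxy]-3-oxocyclohex-1-ene-1-carboxylate
Product: 12 ethyl 4-[2-(benzyloxy)-3-methoxy-5-(methoxycarbonyl)phenoxy]-3-hydroxybenzoate
Conditions: I2 (20 mol %), DMSO, 90 °C
Reagents that add atoms: none
Why: Iodine-mediated oxidative aromatization of a cyclohexenone: α-iodination of the enol, loss of HI to a cyclohexadienone and tautomerization should give the phenol, while DMSO reoxidizes HI to I2; the aryloxy group ends up ortho to the new hydroxyl.

Step 6
Reactants: 12 ethyl 4-[2-(benzyloxy)-3-methoxy-5-(methoxycarbonyl)phenoxy]-3-hydroxybenzoate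
Product: 13 ethyl 4-[2-(benzyloxy)-3-methoxy-5-(methoxycarbonyl)phenoxy]-3-methoxybenzoate
Conditions: MeI, K2CO3, DMF, rt
Reagents that add atoms: iodomethane, CI
Why: Williamson O-methylation of the only free phenol; both esters and the benzyl ether are inert under these conditions.

Step 7
Reactants: 13 ethyl 4-[2-(benzyloxy)-3-methoxy-5-(methoxycarbonyl)phenoxy]-3-methoxybenzoate
Product: 14 {4-(benzyloxy)-3-[4-(hydroxymethyl)-2-methoxyphenoxy]-5-methoxyphenyl}methanol
Conditions: LiAlH4, THF, 0 °C → rt; NaOH/H2O work-up
Reagents that add atoms: none
Why: Hydride reduction of both aryl esters to benzylic alcohols in one operation; the aryl ethers are untouched.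

Step 8
Reactants: 14 {4-(benzyloxy)-3-[4-(hydroxymethyl)-2-methoxyphenoxy]-5-methoxyphenyl}methanol
Product: 15 2-(benzyloxy)-5-(bromomethyl)-1-[4-(bromomethyl)-2-methoxyphenoxy]-3-methoxybenzene
Conditions: PBr3 (0.8 equiv), CH2Cl2, 0 °C; used crude
Reagents that add atoms: phosphorus tribromide, BrP(Br)Br
Why: Conversion of benzylic alcohols to bromides through their phosphite esters; the electron-rich dibromide is expected to be labile and is therefore carried on without purification.

Step 9
Reactants: 16 3-(3,4-dimethoxyphenyl)propanoic acid; 17 (R)-4-benzyl-1,3-oxazolidin-2-one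
Product: 19 (R)-4-benzyl-3-[3-(3,4-dimethoxyphenyl)propanoyl]-1,3-oxazolidin-2-one, via mixed pivalic anhydride 18 (not isolated)
Conditions: t-BuCOCl, Et3N, THF, −20 °C; then LiCl, 17, rt
Reagents that add atoms: none
Why: N-Acylation of the oxazolidinone through a mixed anhydride; the hindered pivaloyl carbonyl directs attack to the arylpropanoyl carbonyl and LiCl activates the auxiliary.

Step 10
Reactants: 19 (R)-4-benzyl-3-[3-(3,4-dimethoxyphenyl)propanoyl]-1,3-oxazolidin-2-one; 20 tert-butyl bromoacetate
Product: 22 tert-butyl (S)-4-[(R)-4-benzyl-2-oxo-1,3-oxazolidin-3-yl]-3-(3,4-dimethoxybenzyl)-4-oxobutanoate, via sodium Z-enolate 21 (not isolated)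
Conditions: NaN(SiMe3)2, THF, −78 °C; then 20, −78 → −40 °C
Reagents that add atoms: none
Why: Evans auxiliary alkylation; the chelated Z-enolate is attacked on the face opposite the benzyl group of the (R)-auxiliary, which places the acetate arm so that the new centre is S, and the diastereomers can be separated at this stage.

Step 11
Reactants: 22 tert-butyl (S)-4-[(R)-4-benzyl-2-oxo-1,3-oxazolidin-3-yl]-3-(3,4-dimethoxybenzyl)-4-oxobutanoate
Product: 24 (S)-4-(3,4-dimethoxybenzyl)dihydrofuran-2(3H)-one, via hydroxy ester 23 (not isolated)
Conditions: LiBH4, MeOH (1 equiv), THF, 0 °C; aqueous work-up; then CF3CO2H, CH2Cl2, rt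
Reagents that add atoms: none
Why: Chemoselective borohydride reduction of the imide carbonyl releases the auxiliary and the primary alcohol while the tert-butyl ester survives; acid then cleaves the tert-butyl ester and the γ-hydroxy acid lactonizes, with the stereocentre untouched.

Step 12
Reactants: 24 (S)-4-(3,4-dimethoxybenzyl)dihydrofuran-2(3H)-one; 15 2-(benzyloxy)-5-(bromomethyl)-1-[4-(bromomethyl)-2-methoxyphenoxy]-3-methoxybenzene
Product: 28 (3S,4S)-3-{4-(benzyloxy)-3-[4-{[(3S,4S)-4-(3,4-dimethoxybenzyl)-2-oxotetrahydrofuran-3-yl]methyl}-2-methoxyphenoxy]-5-methoxybenzyl}-4-(3,4-dimethoxybenzyl)dihydrofuran-2(3H)-one, via lithium enolate 25 (not isolated), via ring-A-alkylated monobromide 26 (not isolated), via ring-B-alkylated monobromide 27 (not isolated)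
Conditions: 24 (2.4 equiv), LiN(SiMe3)2, THF, −78 °C; then 15 (1.0 equiv), DMPU, −78 → −30 °C; excess 24 recovered
Reagents that add atoms: none
Why: Two-directional alkylation of a β-substituted γ-butyrolactone enolate with primary benzylic bromides; each electrophile approaches anti to the C4 veratryl group, so both new C3 centres should be trans to C4 and therefore S.

Step 13
Reactants: 28 the O-benzyl ether of the target
Product: 29 (3S,4S)-4-(3,4-dimethoxybenzyl)-3-{3-[4-{[(3S,4S)-4-(3,4-dimethoxybenzyl)-2-oxotetrahydrofuran-3-yl]methyl}-2-methoxyphenoxy]-4-hydroxy-5-methoxybenzyl}dihydrofuran-2(3H)-one (CNP0183104.1)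
Conditions: H2 (1 atm), Pd/C (10 wt % palladium on carbon), EtOAc/EtOH, rt
Reagents that add atoms: none
Why: Hydrogenolysis of the aryl benzyl ether under neutral conditions; the diaryl ether, the lactones and the C3 centres are not affected.

## Compound list

1 | methyl 3,4-dihydroxy-5-methoxybenzoate | COC(=O)c1cc(O)c(O)c(OC)c1 | starting material
2 | methyl 4-(benzyloxy)-3-hydroxy-5-methoxybenzoate | COC(=O)c1cc(O)c(OCc2ccccc2)c(OC)c1 | intermediate
3 | chloroacetone | CC(=O)CCl | starting material
4 | methyl 4-(benzyloxy)-3-methoxy-5-(2-oxopropoxy)benzoate | COC(=O)c1cc(OCC(C)=O)c(OCc2ccccc2)c(OC)c1 | intermediate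
5 | diethyl oxalate | CCOC(=O)C(=O)OCC | starting material
6 | vinylmagnesium bromide | C=C[Mg]Br | starting material
7 | bromomagnesium alkoxide of ethyl 2-ethoxy-2-hydroxybut-3-enoate (not isolated) | CCOC(=O)C(OCC)(O[Mg]Br)C=C | intermediate
8 | ethyl 2-oxobut-3-enoate | CCOC(=O)C(=O)C=C | intermediate
9 | ethyl 5-[2-(benzyloxy)-3-methoxy-5-(methoxycarbonyl)phenoxy]-2,6-dioxoheptanoate (racemic, not isolated) | CCOC(=O)C(=O)CCC(Oc1cc(C(=O)OC)cc(OC)c1OCc1ccccc1)C(C)=O | intermediate
10 | ethyl 4-[2-(benzyloxy)-3-methoxy-5-(methoxycarbonyl)phenoxy]-1-hydroxy-3-oxocyclohexane-1-carboxylate (mixture of diastereomers, not isolated) | CCOC(=O)C1(O)CC(=O)C(Oc2cc(C(=O)OC)cc(OC)c2OCc2ccccc2)CC1 | intermediate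
11 | ethyl 4-[2-(benzyloxy)-3-methoxy-5-(methoxycarbonyl)phenoxy]-3-oxocyclohex-1-ene-1-carboxylate (racemic) | CCOC(=O)C1=CC(=O)C(Oc2cc(C(=O)OC)cc(OC)c2OCc2ccccc2)CC1 | intermediate
12 | ethyl 4-[2-(benzyloxy)-3-methoxy-5-(methoxycarbonyl)phenoxy]-3-hydroxybenzoate | CCOC(=O)c1ccc(Oc2cc(C(=O)OC)cc(OC)c2OCc2ccccc2)c(O)c1 | intermediate
13 | ethyl 4-[2-(benzyloxy)-3-methoxy-5-(methoxycarbonyl)phenoxy]-3-methoxybenzoate | CCOC(=O)c1ccc(Oc2cc(C(=O)OC)cc(OC)c2OCc2ccccc2)c(OC)c1 | intermediate
14 | {4-(benzyloxy)-3-[4-(hydroxymethyl)-2-methoxyphenoxy]-5-methoxyphenyl}methanol | OCc1ccc(Oc2cc(CO)cc(OC)c2OCc2ccccc2)c(OC)c1 | intermediate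
15 | 2-(benzyloxy)-5-(bromomethyl)-1-[4-(bromomethyl)-2-methoxyphenoxy]-3-methoxybenzene | BrCc1ccc(Oc2cc(CBr)cc(OC)c2OCc2ccccc2)c(OC)c1 | intermediate
16 | 3-(3,4-dimethoxyphenyl)propanoic acid | COc1ccc(CCC(=O)O)cc1OC | starting material
17 | (R)-4-benzyl-1,3-oxazolidin-2-one | O=C1OC[C@@H](Cc2ccccc2)N1 | starting material
18 | 3-(3,4-dimethoxyphenyl)propanoic pivalic anhydride (not isolated) | COc1ccc(CCC(=O)OC(=O)C(C)(C)C)cc1OC | intermediate
19 | (R)-4-benzyl-3-[3-(3,4-dimethoxyphenyl)propanoyl]-1,3-oxazolidin-2-one | COc1ccc(CCC(=O)N2[C@H](Cc3ccccc3)COC2=O)cc1OC | intermediate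
20 | tert-butyl bromoacetate | CC(C)(C)OC(=O)CBr | starting material
21 | sodium (Z)-enolate of imide 19 (not isolated) | COc1ccc(C/C=C(\O[Na])N2[C@H](Cc3ccccc3)COC2=O)cc1OC | intermediate
22 | tert-butyl (S)-4-[(R)-4-benzyl-2-oxo-1,3-oxazolidin-3-yl]-3-(3,4-dimethoxybenzyl)-4-oxobutanoate | COc1ccc(C[C@@H](CC(=O)OC(C)(C)C)C(=O)N2[C@H](Cc3ccccc3)COC2=O)cc1OC | intermediate
23 | tert-butyl (S)-3-(3,4-dimethoxybenzyl)-4-hydroxybutanoate (not isolated) | COc1ccc(C[C@@H](CC(=O)OC(C)(C)C)CO)cc1OC | intermediate
24 | (S)-4-(3,4-dimethoxybenzyl)dihydrofuran-2(3H)-one | COc1ccc(C[C@@H]2COC(=O)C2)cc1OC | intermediate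
25 | lithium enolate of lactone 24 (not isolated) | COc1ccc(C[C@@H]2COC(O[Li])=C2)cc1OC | intermediate
26 | (3S,4S)-3-{4-[2-(benzyloxy)-5-(bromomethyl)-3-methoxyphenoxy]-3-methoxybenzyl}-4-(3,4-dimethoxybenzyl)dihydrofuran-2(3H)-one (not isolated) | COc1ccc(C[C@@H]2COC(=O)[C@H]2Cc2ccc(Oc3cc(CBr)cc(OC)c3OCc3ccccc3)c(OC)c2)cc1OC | intermediate
27 | (3S,4S)-3-{4-(benzyloxy)-3-[4-(bromomethyl)-2-methoxyphenoxy]-5-methoxybenzyl}-4-(3,4-dimethoxybenzyl)dihydrofuran-2(3H)-one (not isolated) | BrCc1ccc(Oc2cc(C[C@@H]3C(=O)OC[C@H]3Cc3ccc(OC)c(OC)c3)cc(OC)c2OCc2ccccc2)c(OC)c1 | intermediate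
28 | (3S,4S)-3-{4-(benzyloxy)-3-[4-{[(3S,4S)-4-(3,4-dimethoxybenzyl)-2-oxotetrahydrofuran-3-yl]methyl}-2-methoxyphenoxy]-5-methoxybenzyl}-4-(3,4-dimethoxybenzyl)dihydrofuran-2(3H)-one | COc1ccc(C[C@@H]2COC(=O)[C@H]2Cc2ccc(Oc3cc(C[C@@H]4C(=O)OC[C@H]4Cc4ccc(OC)c(OC)c4)cc(OC)c3OCc3ccccc3)c(OC)c2)cc1OC | intermediate
29 | (3S,4S)-4-(3,4-dimethoxybenzyl)-3-{3-[4-{[(3S,4S)-4-(3,4-dimethoxybenzyl)-2-oxotetrahydrofuran-3-yl]methyl}-2-methoxyphenoxy]-4-hydroxy-5-methoxybenzyl}dihydrofuran-2(3H)-one (CNP0183104.1) | COc1ccc(C[C@@H]2COC(=O)[C@H]2Cc2ccc(Oc3cc(C[C@@H]4C(=O)OC[C@H]4Cc4ccc(OC)c(OC)c4)cc(OC)c3O)c(OC)c2)cc1OC | target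

## Step count and least certain steps

Total: 13 steps. Longest linear sequence: 9 steps from compound 1 (steps 1, 2, 4, 5, 6, 7, 8, 12, 13). Steps 9 to 11 (lactone 24) and step 3 (ketoester 8) are side branches.

**Step 4 (key step).**
- What may go wrong: enamine formation and Michael addition on the methyl side of 4 and not on the aryloxy side, which would lead to a 2-aryloxy isomer of ring A. Self-condensation or polymerization of the very reactive acceptor 8 may outrun the addition, and a second Michael addition may follow the first.
- Fallback: it sets out from phenol 2 and returns at diol 14, giving up the de novo construction of ring A for a known aryl C–O bond formation. Nucleophilic aromatic substitution of 2 on 4-fluoro-3-methoxybenzaldehyde (K2CO3, DMF, 120 °C), with the para-formyl group activating the fluoride, should give methyl 4-(benzyloxy)-3-(4-formyl-2-methoxyphenoxy)-5-methoxybenzoate F1. LiAlH4 in THF then reduces the aldehyde and the ester together to 14.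

**Step 3.**
- What may go wrong: a second Grignard addition to the ketone if the tetrahedral adduct collapses before the quench, and oligomerization or hetero-Diels–Alder dimerization of 8 during concentration or storage.
- Fallback: it sets out from 6 and returns at 8. Addition of 6 to ethyl glyoxylate (THF, −78 °C) gives ethyl 2-hydroxybut-3-enoate F2, a storable allylic alcohol. F2 is oxidized with Dess–Martin periodinane (CH2Cl2, 0 °C) immediately before step 4, so that 8 is never stored or concentrated.

**Step 5.**
- What may go wrong: acid-promoted loss of the aryloxy group by elimination, which aromatizes the ring without oxidation and destroys the ether, and electrophilic iodination of the newly formed phenol ring.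
- Fallback: it sets out from 11 and returns at 12. Soft enolization (Me3SiOTf, Et3N, CH2Cl2, 0 °C) gives the cross-conjugated silyl dienol ether, ethyl 4-[2-(benzyloxy)-3-methoxy-5-(methoxycarbonyl)phenoxy]-3-[(trimethylsilyl)oxy]cyclohexa-1,3-diene-1-carboxylate F3. Dehydrogenation with DDQ (dioxane, rt) gives the aryl silyl ether, ethyl 4-[2-(benzyloxy)-3-methoxy-5-(methoxycarbonyl)phenoxy]-3-[(trimethylsilyl)oxy]benzoate F4. Dilute HCl in THF cleaves the silyl ether to 12.

**Step 12.**
- What may go wrong: incomplete alkylation at the second arm, ionization and self-condensation of the electron-rich dibromide 15 before it is consumed, proton transfer between product and enolate leading to epimerization or double alkylation at C3, and erosion of trans selectivity.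
- Fallback: it sets out from diol 14 and lactone 24 and returns at target 29, bypassing 15 and 28. MnO2 (CH2Cl2, rt) oxidizes 14 to 4-(benzyloxy)-3-(4-formyl-2-methoxyphenoxy)-5-methoxybenzaldehyde F5. Aldol addition of the lithium enolate 25 (2.4 equiv, THF, −78 °C) occurs anti to the C4 substituent and gives the bis(β-hydroxy lactone) F6, trans in each lactone and a mixture only at the two carbinol carbons. One hydrogenolysis (H2, Pd/C, AcOH, cat. HClO4) removes both benzylic hydroxyl groups and the benzyl ether.

## Further compounds

F1 | step 4 | methyl 4-(benzyloxy)-3-(4-formyl-2-methoxyphenoxy)-5-methoxybenzoate | COC(=O)c1cc(Oc2ccc(C=O)cc2OC)c(OCc2ccccc2)c(OC)c1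
F2 | step 3 | ethyl 2-hydroxybut-3-enoate (racemic) | CCOC(=O)C(O)C=C
F3 | step 5 | ethyl 4-[2-(benzyloxy)-3-methoxy-5-(methoxycarbonyl)phenoxy]-3-[(trimethylsilyl)oxy]cyclohexa-1,3-diene-1-carboxylate | CCOC(=O)C1=CC(O[Si](C)(C)C)=C(Oc2cc(C(=O)OC)cc(OC)c2OCc2ccccc2)CC1
F4 | step 5 | ethyl 4-[2-(benzyloxy)-3-methoxy-5-(methoxycarbonyl)phenoxy]-3-[(trimethylsilyl)oxy]benzoate | CCOC(=O)c1ccc(Oc2cc(C(=O)OC)cc(OC)c2OCc2ccccc2)c(O[Si](C)(C)C)c1
F5 | step 12 | 4-(benzyloxy)-3-(4-formyl-2-methoxyphenoxy)-5-methoxybenzaldehyde | COc1cc(C=O)ccc1Oc1cc(C=O)cc(OC)c1OCc1ccccc1
F6 | step 12 | bis(β-hydroxy lactone) from F5 and two molecules of 24, trans in each lactone, carbinol carbons unassigned | COc1ccc(C[C@@H]2COC(=O)[C@H]2C(O)c2ccc(Oc3cc(C(O)[C@@H]4C(=O)OC[C@H]4Cc4ccc(OC)c(OC)c4)cc(OC)c3OCc3ccccc3)c(OC)c2)cc1OC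
A1 | alternative 1 | (S)-4-(3,4-dimethoxybenzyl)dihydrofuran-2(3H)-one | COc1ccc(C[C@@H]2COC(=O)C2)cc1OC
A2 | alternative 1 | 3-(3,4-dimethoxybenzyl)cyclobutan-1-one | COc1ccc(CC2CC(=O)C2)cc1OC
A3 | alternative 2 | O-benzyl diaryl ether bis[(E)-2-(arylmethyl)-3-(3,4-dimethoxybenzyl)hex-4-enoic acid] | C/C=C/[C@@H](Cc1ccc(OC)c(OC)c1)[C@@H](C(=O)O)Cc1ccc(Oc2cc(C[C@H](C(=O)O)[C@H](Cc3ccc(OC)c(OC)c3)/C=C/C)cc(OC)c2OCc2ccccc2)c(OC)c1
A4 | alternative 3 | O-benzyl ether of the target | COc1ccc(C[C@@H]2COC(=O)[C@H]2Cc2ccc(Oc3cc(C[C@@H]4C(=O)OC[C@H]4Cc4ccc(OC)c(OC)c4)cc(OC)c3OCc3ccccc3)c(OC)c2)cc1OC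
A5 | alternative 3 | 2-(benzyloxy)-5-(bromomethyl)-1-[4-(bromomethyl)-2-methoxyphenoxy]-3-methoxybenzene | BrCc1ccc(Oc2cc(CBr)cc(OC)c2OCc2ccccc2)c(OC)c1
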